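**Strategy.** Ring A is traced back to an open chain. Its ether carbon C2 lies between the hydroxylated carbons C1 and C3, with the third hydroxyl on C5, which is the oxygen pattern of C4 of a 4-aryloxy-3,5-dioxoheptanedioate between its two ketones. One Claisen closure, chain C2 onto the C7 ester, forms the only new C–C bond, closes ring A and aromatises it with three free hydroxyls and the A–B ether already in place. The precursor is the 1-tert-butyl 7-methyl diester whose aryloxy group is the permethylated B–H heptamer, built convergently from a two-ring bromo aldehyde block. The ester pair fixes which end attacks and lets one final step remove ester, CO2 and all methyl ethers.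

Key step: step 17

Remark on conventions and on what is left uncontrolled:
- Rings are lettered A–H in the order of the target SMILES; every oxygen of rings B–H that is not an ether bridge is carried as OMe.
- Ring B: C1 bears the group that becomes the A–B oxygen, C3 and C4 bear OMe, C5 bears the bridge to ring C.
- Rings C, E, G: C1 bears the bridge to B, D or F; C2 bears the bridge to D, F or H (or the functional group named); C3–C5 bear OMe.
- Rings D, F: C1 bears the bridge to C or E, C4 the bridge to E or G, C3 and C5 bear OMe. Ring H is 3,4,5-trimethoxyphenyl.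
- "Ar" is the B–H heptamer aryl group with eighteen OMe. Chain carbons run C1 (tert-butyl ester) to C7 (methyl ester).
- The target has no stereocentre. Alkene geometry in 26, 27 and 29 and the labile sp3 centre of 4, 29 and 30 are not controlled and are erased later.

**Step 1**
Reactants: 1 3,4,5-trimethoxyaniline
Product: 3 5-fluoro-1,2,3-trimethoxybenzene, via 3,4,5-trimethoxybenzenediazonium fluoride 2 (not isolated)
Conditions: NaNO2, HF–pyridine, 0 °C; then 85 °C
Reagents that add atoms: hydrogen fluoride, F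
Why: Balz–Schiemann-type fluorodediazoniation (diazotisation, then thermal loss of N2 with capture by fluoride) is an established route from alkoxyanilines to aryl fluorides, and the symmetric ring allows only one product.

**Step 2**
Reactants: 3 5-fluoro-1,2,3-trimethoxybenzene
Product: 5 6-fluoro-2,3,4-trimethoxybenzaldehyde, via chloro(methoxy)methyl arene 4 (not isolated)
Conditions: Cl2CHOMe, TiCl4, CH2Cl2, 0 °C; then H2O
Reagents that add atoms: dichloromethyl methyl ether, COC(Cl)Cl; water, O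
Why: Rieche formylation can only occur at the two equivalent free positions, each ortho and para to methoxy groups, so the aldehyde should emerge with fluorine ortho to it, ready for SNAr.

**Step 3**
Reactants: 6 4-bromo-2,6-dimethoxyphenol; 5 6-fluoro-2,3,4-trimethoxybenzaldehyde
Product: 7 6-(4-bromo-2,6-dimethoxyphenoxy)-2,3,4-trimethoxybenzaldehyde (two-ring block)
Conditions: K2CO3, DMF, 120 °C
Reagents that add atoms: none
Why: SNAr through a Meisenheimer complex: the fluoride ortho to the formyl group is displaced by the 2,6-dimethoxyphenoxide at a carbon flanked only by H and CHO, while the unactivated aryl bromide is inert without a metal.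

**Step 4**
Reactants: 8 3-hydroxy-4,5-dimethoxybenzaldehyde
Product: 9 5-(5,5-dimethyl-1,3-dioxan-2-yl)-2,3-dimethoxyphenol
Conditions: 2,2-dimethylpropane-1,3-diol, TsOH (cat.), toluene, reflux, Dean–Stark
Reagents that add atoms: 2,2-dimethylpropane-1,3-diol, CC(C)(CO)CO
Why: acid-catalysed acetalisation with azeotropic removal of water masks the aldehyde that later becomes the ring B phenol, so that it is blind to the three intervening Baeyer–Villiger oxidations; the free phenol is unaffected.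

**Step 5**
Reactants: 9 ring B acetal phenol; 5 6-fluoro-2,3,4-trimethoxybenzaldehyde
Product: 10 B–C aldehyde 6-[5-(5,5-dimethyl-1,3-dioxan-2-yl)-2,3-dimethoxyphenoxy]-2,3,4-trimethoxybenzaldehyde
Conditions: K2CO3, DMF, 120 °C
Reagents that add atoms: none
Why: SNAr as in step 3, the ring B phenoxide (one ortho methoxy group) displacing the ortho-formyl fluoride; the acetal is stable to carbonate.

**Step 6**
Reactants: 10 B–C aldehyde
Product: 12 B–C phenol 6-[5-(5,5-dimethyl-1,3-dioxan-2-yl)-2,3-dimethoxyphenoxy]-2,3,4-trimethoxyphenol, via aryl formate 11 (not isolated)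
Conditions: mCPBA, NaHCO3 (buffer), CH2Cl2, 0 °C to rt; then K2CO3 (cat.), MeOH, rt
Reagents that add atoms: mCPBA, O=C(OO)c1cccc(Cl)c1
Why: Baeyer–Villiger (Dakin-type) oxidation: the electron-rich ring C aryl group, flanked by two oxygens, migrates in the Criegee adduct in preference to H, and methanolysis of the aryl formate frees the C2 phenol while the buffer protects the acetal.

**Step 7**
Reactants: 12 B–C phenol; 7 two-ring bromo aldehyde block
Product: 13 B–C–D–E tetramer aldehyde (ring C C2–O–ring D C1; ring E C2–CHO)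
Conditions: CuI (10 mol %), picolinic acid (20 mol %), K3PO4, DMSO, 90 °C
Reagents that add atoms: none
Why: Ullmann diaryl ether synthesis: the copper phenoxide of 12 should couple with the aryl bromide of 7, which has two ortho hydrogens, under picolinic acid ligation, a system developed for phenols with two ortho substituents; the aldehyde of 7 is a spectator.

**Step 8**
Reactants: 13 B–C–D–E tetramer aldehyde
Product: 15 B–C–D–E tetramer phenol (ring E C2–OH), via aryl formate 14 (not isolated)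
Conditions: mCPBA, NaHCO3 (buffer), CH2Cl2, 0 °C to rt; then K2CO3 (cat.), MeOH, rt
Reagents that add atoms: mCPBA, O=C(OO)c1cccc(Cl)c1
Why: Baeyer–Villiger oxidation and formate methanolysis as in step 6, the ring E aldehyde having the same 2,6-dioxygenated environment that favours aryl migration.

**Step 9**
Reactants: 15 B–C–D–E tetramer phenol; 7 two-ring bromo aldehyde block
Product: 16 B–G hexamer aldehyde (ring E C2–O–ring F C1; ring G C2–CHO)
Conditions: CuI (10 mol %), picolinic acid (20 mol %), K3PO4, DMSO, 90 °C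
Reagents that add atoms: none
Why: Ullmann diaryl ether synthesis as in step 7; the second use of block 7 adds rings F and G in one bond-forming event.

**Step 10**
Reactants: 16 B–G hexamer aldehyde
Product: 18 B–G hexamer phenol (ring G C2–OH), via aryl formate 17 (not isolated)
Conditions: mCPBA, NaHCO3 (buffer), CH2Cl2, 0 °C to rt; then K2CO3 (cat.), MeOH, rt
Reagents that add atoms: mCPBA, O=C(OO)c1cccc(Cl)c1
Why: Baeyer–Villiger oxidation and formate methanolysis as in steps 6 and 8.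

**Step 11**
Reactants: 18 B–G hexamer phenol; 19 5-bromo-1,2,3-trimethoxybenzene
Product: 20 B–H heptamer acetal (ring G C2–O–ring H; ring B C1 still the dioxane acetal)
Conditions: CuI (10 mol %), picolinic acid (20 mol %), K3PO4, DMSO, 100 °C
Reagents that add atoms: none
Why: Ullmann diaryl ether synthesis with an aryl bromide that has two ortho hydrogens and can be used in excess, which completes the seven-ring ether chain.

**Step 12**
Reactants: 20 B–H heptamer acetal
Product: 21 B–H heptamer aldehyde (ring B C1–CHO)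
Conditions: 1 M HCl, THF, rt
Reagents that add atoms: water, O
Why: acid-catalysed acetal hydrolysis under conditions that leave aryl methyl ethers and diaryl ethers untouched.

**Step 13**
Reactants: 21 B–H heptamer aldehyde
Product: 23 B–H heptamer phenol ArOH (ring B C1–OH), via aryl formate 22 (not isolated)
Conditions: mCPBA, NaHCO3 (buffer), CH2Cl2, 0 °C to rt; then K2CO3 (cat.), MeOH, rt
Reagents that add atoms: mCPBA, O=C(OO)c1cccc(Cl)c1
Why: Baeyer–Villiger oxidation and formate methanolysis: the ring B aldehyde has a para methoxy group, so aryl migration should prevail as it does for 3,4,5-trimethoxybenzaldehyde, giving the only free phenol of the heptamer.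

**Step 14**
Reactants: 23 heptamer phenol ArOH; 24 tert-butyl 4-chloro-3-oxobutanoate
Product: 25 tert-butyl 4-(ArO)-3-oxobutanoate
Conditions: NaH (2.2 equiv), NaI (cat.), THF–DMF, 0 °C to 50 °C
Reagents that add atoms: none
Why: Williamson ether synthesis: the unhindered ring B phenoxide (two ortho hydrogens) displaces the primary chloride, the acidic methylene of 24 being held as its sodium enolate by the second equivalent of NaH.

**Step 15**
Reactants: 25 tert-butyl 4-(ArO)-3-oxobutanoate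
Product: 27 1-tert-butoxy-1,3-bis(trimethylsilyloxy)-4-(ArO)buta-1,3-diene, via mono(silyl enol ether) 26 (not isolated)
Conditions: Me3SiCl, Et3N, toluene, rt; then LiN(i-Pr)2, THF, −78 °C, Me3SiCl
Reagents that add atoms: chlorotrimethylsilane, C[Si](C)(C)Cl
Why: Chan-type bis(silyl enol ether) formation: Et3N/Me3SiCl silylates the β-keto ester enol, and LiN(i-Pr)2 then removes the γ-proton on the aryloxy carbon so that the ester enolate is silylated on oxygen.

**Step 16**
Reactants: 27 bis(silyloxy)diene; 28 methyl 3-chloro-3-oxopropanoate (methyl malonyl chloride)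
Product: 30 1-tert-butyl 7-methyl 4-(ArO)-3,5-dioxoheptanedioate (racemic at C4 and largely enolised), via C3 silyl enol ether 29 (not isolated)
Conditions: CH2Cl2, −78 °C to rt; then aq. NH4Cl
Reagents that add atoms: none
Why: Mukaiyama-type γ-acylation: the terminal, aryloxy-bearing carbon of the bis(silyloxy)diene attacks the acid chloride without added base, which puts the second β-keto ester arm on C4 and avoids both enolisation of 28 and any activated aryloxymalonic acid, a species that would lose CO2.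

**Step 17**
Reactants: 30 1-tert-butyl 7-methyl 4-(ArO)-3,5-dioxoheptanedioate
Product: 31 tert-butyl 3-(ArO)-2,4,6-trihydroxybenzoate
Conditions: NaOMe (4 equiv), MeOH–THF, 0 °C to rt, Ar; then cold 1 M HCl
Reagents that add atoms: none
Why: Methoxide generates the enolate at C2, between the tert-butyl ester and the C3 ketone, which adds to the C7 methyl ester carbonyl; loss of methoxide gives a cyclohexane-1,3,5-trione that enolises at once to the aromatic trihydroxybenzoate, C4 with its aryloxy group becoming the ring carbon between two hydroxyls. The closest known reaction is the base-mediated Claisen (Dieckmann) cyclisation of 3,5-dioxopimelates and related triketide chains to phloroglucinol carboxylates. Ring A closes in a 6-exo-trig (enolendo) mode; no stereocentre is formed and the labile one at C4 disappears on aromatisation. The step needs C-acylation from C2 and not from C6, C4 or an enol oxygen: the tert-butyl ester is a poor acceptor, so closure of C6 onto C1 is suppressed; the C4 enolate can reach only four-membered rings; and any pyranone from O-acylation is reopened by methoxide whereas the aromatic phenoxide is not, so the equilibria drain to ring A. The eighteen methyl ethers and seven diaryl ethers are inert to methoxide.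

**Step 18**
Reactants: 31 tert-butyl 3-(ArO)-2,4,6-trihydroxybenzoate
Product: 33 CNP0175816.0 (target), via free trihydroxybenzoic acid 32 (not isolated)
Conditions: BBr3 (excess), CH2Cl2, −78 °C to rt; then H2O, 60 °C, Ar
Reagents that add atoms: none
Why: BBr3 ether and ester cleavage followed by protodecarboxylation: the boron-complexed methyl ethers and the tert-butyl ester lose their alkyl groups to bromide while diaryl ether bonds offer no sp3 carbon, and the 2,4,6-trihydroxybenzoic acid released on hydrolysis loses CO2 through ipso protonation on warming.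

**Compound list**

1 | 3,4,5-trimethoxyaniline | COc1cc(N)cc(OC)c1OC | starting material
2 | 3,4,5-trimethoxybenzenediazonium fluoride | COc1cc([N+]#N)cc(OC)c1OC.[F-] | intermediate (not isolated)
3 | 5-fluoro-1,2,3-trimethoxybenzene | COc1cc(F)cc(OC)c1OC | intermediate
4 | 2-[chloro(methoxy)methyl]-1-fluoro-3,4,5-trimethoxybenzene (racemic) | COC(Cl)c1c(F)cc(OC)c(OC)c1OC | intermediate (not isolated)
5 | 6-fluoro-2,3,4-trimethoxybenzaldehyde | O=Cc1c(F)cc(OC)c(OC)c1OC | intermediate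
6 | 4-bromo-2,6-dimethoxyphenol | COc1cc(Br)cc(OC)c1O | starting material
7 | 6-(4-bromo-2,6-dimethoxyphenoxy)-2,3,4-trimethoxybenzaldehyde (two-ring block) | O=Cc1c(Oc2c(OC)cc(Br)cc2OC)cc(OC)c(OC)c1OC | intermediate
8 | 3-hydroxy-4,5-dimethoxybenzaldehyde | O=Cc1cc(O)c(OC)c(OC)c1 | starting material
9 | 5-(5,5-dimethyl-1,3-dioxan-2-yl)-2,3-dimethoxyphenol | CC1(C)COC(OC1)c1cc(O)c(OC)c(OC)c1 | intermediate
10 | B–C aldehyde, 6-[5-(5,5-dimethyl-1,3-dioxan-2-yl)-2,3-dimethoxyphenoxy]-2,3,4-trimethoxybenzaldehyde | CC1(C)COC(OC1)c1cc(OC)c(OC)c(Oc2cc(OC)c(OC)c(OC)c2C=O)c1 | intermediate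
11 | formate ester of B–C phenol 12 | CC1(C)COC(OC1)c1cc(OC)c(OC)c(Oc2cc(OC)c(OC)c(OC)c2OC=O)c1 | intermediate (not isolated)
12 | B–C phenol, 6-[5-(5,5-dimethyl-1,3-dioxan-2-yl)-2,3-dimethoxyphenoxy]-2,3,4-trimethoxyphenol | CC1(C)COC(OC1)c1cc(OC)c(OC)c(Oc2cc(OC)c(OC)c(OC)c2O)c1 | intermediate
13 | B–C–D–E tetramer aldehyde (ring B C1 acetal, ring E C2–CHO, ten OMe) | CC1(C)COC(OC1)c1cc(OC)c(OC)c(Oc2cc(OC)c(OC)c(OC)c2Oc2cc(OC)c(Oc3cc(OC)c(OC)c(OC)c3C=O)c(OC)c2)c1 | intermediate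
14 | formate ester of tetramer phenol 15 | CC1(C)COC(OC1)c1cc(OC)c(OC)c(Oc2cc(OC)c(OC)c(OC)c2Oc2cc(OC)c(Oc3cc(OC)c(OC)c(OC)c3OC=O)c(OC)c2)c1 | intermediate (not isolated)
15 | B–C–D–E tetramer phenol (ring E C2–OH) | CC1(C)COC(OC1)c1cc(OC)c(OC)c(Oc2cc(OC)c(OC)c(OC)c2Oc2cc(OC)c(Oc3cc(OC)c(OC)c(OC)c3O)c(OC)c2)c1 | intermediate
16 | B–G hexamer aldehyde (ring G C2–CHO, fifteen OMe) | CC1(C)COC(OC1)c1cc(OC)c(OC)c(Oc2cc(OC)c(OC)c(OC)c2Oc2cc(OC)c(Oc3cc(OC)c(OC)c(OC)c3Oc3cc(OC)c(Oc4cc(OC)c(OC)c(OC)c4C=O)c(OC)c3)c(OC)c2)c1 | intermediate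
17 | formate ester of hexamer phenol 18 | CC1(C)COC(OC1)c1cc(OC)c(OC)c(Oc2cc(OC)c(OC)c(OC)c2Oc2cc(OC)c(Oc3cc(OC)c(OC)c(OC)c3Oc3cc(OC)c(Oc4cc(OC)c(OC)c(OC)c4OC=O)c(OC)c3)c(OC)c2)c1 | intermediate (not isolated)
18 | B–G hexamer phenol (ring G C2–OH) | CC1(C)COC(OC1)c1cc(OC)c(OC)c(Oc2cc(OC)c(OC)c(OC)c2Oc2cc(OC)c(Oc3cc(OC)c(OC)c(OC)c3Oc3cc(OC)c(Oc4cc(OC)c(OC)c(OC)c4O)c(OC)c3)c(OC)c2)c1 | intermediate
19 | 5-bromo-1,2,3-trimethoxybenzene | COc1cc(Br)cc(OC)c1OC | starting material
20 | B–H heptamer acetal (ring B C1 dioxane acetal, eighteen OMe) | CC1(C)COC(OC1)c1cc(OC)c(OC)c(Oc2cc(OC)c(OC)c(OC)c2Oc2cc(OC)c(Oc3cc(OC)c(OC)c(OC)c3Oc3cc(OC)c(Oc4cc(OC)c(OC)c(OC)c4Oc4cc(OC)c(OC)c(OC)c4)c(OC)c3)c(OC)c2)c1 | intermediate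
21 | B–H heptamer aldehyde (ring B C1–CHO) | O=Cc1cc(OC)c(OC)c(Oc2cc(OC)c(OC)c(OC)c2Oc2cc(OC)c(Oc3cc(OC)c(OC)c(OC)c3Oc3cc(OC)c(Oc4cc(OC)c(OC)c(OC)c4Oc4cc(OC)c(OC)c(OC)c4)c(OC)c3)c(OC)c2)c1 | intermediate
22 | formate ester of heptamer phenol 23 | O=COc1cc(OC)c(OC)c(Oc2cc(OC)c(OC)c(OC)c2Oc2cc(OC)c(Oc3cc(OC)c(OC)c(OC)c3Oc3cc(OC)c(Oc4cc(OC)c(OC)c(OC)c4Oc4cc(OC)c(OC)c(OC)c4)c(OC)c3)c(OC)c2)c1 | intermediate (not isolated)
23 | B–H heptamer phenol ArOH (ring B C1–OH, eighteen OMe) | Oc1cc(OC)c(OC)c(Oc2cc(OC)c(OC)c(OC)c2Oc2cc(OC)c(Oc3cc(OC)c(OC)c(OC)c3Oc3cc(OC)c(Oc4cc(OC)c(OC)c(OC)c4Oc4cc(OC)c(OC)c(OC)c4)c(OC)c3)c(OC)c2)c1 | intermediate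
24 | tert-butyl 4-chloro-3-oxobutanoate | CC(C)(C)OC(=O)CC(=O)CCl | starting material
25 | tert-butyl 4-(ArO)-3-oxobutanoate | CC(C)(C)OC(=O)CC(=O)COc1cc(OC)c(OC)c(Oc2cc(OC)c(OC)c(OC)c2Oc2cc(OC)c(Oc3cc(OC)c(OC)c(OC)c3Oc3cc(OC)c(Oc4cc(OC)c(OC)c(OC)c4Oc4cc(OC)c(OC)c(OC)c4)c(OC)c3)c(OC)c2)c1 | intermediate
26 | tert-butyl 4-(ArO)-3-(trimethylsilyloxy)but-2-enoate (geometry not defined) | CC(C)(C)OC(=O)C=C(O[Si](C)(C)C)COc1cc(OC)c(OC)c(Oc2cc(OC)c(OC)c(OC)c2Oc2cc(OC)c(Oc3cc(OC)c(OC)c(OC)c3Oc3cc(OC)c(Oc4cc(OC)c(OC)c(OC)c4Oc4cc(OC)c(OC)c(OC)c4)c(OC)c3)c(OC)c2)c1 | intermediate (not isolated)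
27 | 1-tert-butoxy-1,3-bis(trimethylsilyloxy)-4-(ArO)buta-1,3-diene (geometry not defined) | CC(C)(C)OC(O[Si](C)(C)C)=CC(O[Si](C)(C)C)=COc1cc(OC)c(OC)c(Oc2cc(OC)c(OC)c(OC)c2Oc2cc(OC)c(Oc3cc(OC)c(OC)c(OC)c3Oc3cc(OC)c(Oc4cc(OC)c(OC)c(OC)c4Oc4cc(OC)c(OC)c(OC)c4)c(OC)c3)c(OC)c2)c1 | intermediate
28 | methyl 3-chloro-3-oxopropanoate | COC(=O)CC(Cl)=O | starting material
29 | 1-tert-butyl 7-methyl 4-(ArO)-5-oxo-3-(trimethylsilyloxy)hept-2-enedioate (racemic, geometry not defined) | CC(C)(C)OC(=O)C=C(O[Si](C)(C)C)C(Oc1cc(OC)c(OC)c(Oc2cc(OC)c(OC)c(OC)c2Oc2cc(OC)c(Oc3cc(OC)c(OC)c(OC)c3Oc3cc(OC)c(Oc4cc(OC)c(OC)c(OC)c4Oc4cc(OC)c(OC)c(OC)c4)c(OC)c3)c(OC)c2)c1)C(=O)CC(=O)OC | intermediate (not isolated)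
30 | 1-tert-butyl 7-methyl 4-(ArO)-3,5-dioxoheptanedioate (racemic at C4; key-step precursor) | CC(C)(C)OC(=O)CC(=O)C(Oc1cc(OC)c(OC)c(Oc2cc(OC)c(OC)c(OC)c2Oc2cc(OC)c(Oc3cc(OC)c(OC)c(OC)c3Oc3cc(OC)c(Oc4cc(OC)c(OC)c(OC)c4Oc4cc(OC)c(OC)c(OC)c4)c(OC)c3)c(OC)c2)c1)C(=O)CC(=O)OC | intermediate
31 | tert-butyl 3-(ArO)-2,4,6-trihydroxybenzoate (key-step product; ring A free, eighteen OMe) | CC(C)(C)OC(=O)c1c(O)cc(O)c(Oc2cc(OC)c(OC)c(Oc3cc(OC)c(OC)c(OC)c3Oc3cc(OC)c(Oc4cc(OC)c(OC)c(OC)c4Oc4cc(OC)c(Oc5cc(OC)c(OC)c(OC)c5Oc5cc(OC)c(OC)c(OC)c5)c(OC)c4)c(OC)c3)c2)c1O | intermediate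
32 | 2,4,6-trihydroxy-3-(heptamer-oxy)benzoic acid with all twenty-one hydroxyls free | OC(=O)c1c(O)cc(O)c(Oc2cc(O)c(O)c(Oc3cc(O)c(O)c(O)c3Oc3cc(O)c(Oc4cc(O)c(O)c(O)c4Oc4cc(O)c(Oc5cc(O)c(O)c(O)c5Oc5cc(O)c(O)c(O)c5)c(O)c4)c(O)c3)c2)c1O | intermediate (not isolated)
33 | CNP0175816.0 | Oc1cc(O)c(Oc2cc(O)c(O)c(Oc3cc(O)c(O)c(O)c3Oc3cc(O)c(Oc4cc(O)c(O)c(O)c4Oc4cc(O)c(Oc5cc(O)c(O)c(O)c5Oc5cc(O)c(O)c(O)c5)c(O)c4)c(O)c3)c2)c(O)c1 | target

**Step count and risks**

Total: 18 steps. Longest linear sequence: 16 steps (steps 1, 2 and 5–18, from 3,4,5-trimethoxyaniline).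

Most likely to fail, in this order:

Step 17. The chain may rest at the O-acylated pyranone, or methoxide may cut the aryloxy diketone by retro-Claisen cleavage before the carbon nucleophile closes the ring. The fallback makes ring A from a preformed arene instead of a chain. It sets out from phenol 23: SNAr with 4-fluoro-3,5-dimethoxybenzaldehyde (O=Cc1cc(OC)c(F)c(OC)c1; K2CO3, DMSO, 130 °C) should give the octamer aldehyde F1. Baeyer–Villiger oxidation (mCPBA, then K2CO3/MeOH) passes through the octamer formate F2 to the octamer phenol F3, whose ring A already has the ether carbon between two methoxy groups and the third oxygen para to it. BBr3 in CH2Cl2 then cleaves twenty methyl ethers and the sequence comes back at 33.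

Step 9. Bond formation at a phenol oxygen flanked by an aryloxy and a methoxy group may be slower than reduction of the C–Br bond of 7, the more so as the phenol grows. The fallback replaces the copper coupling by two SNAr reactions. From phenol 15, 4-fluoro-2,6-dimethoxybenzaldehyde (O=Cc1c(OC)cc(F)cc1OC; K2CO3, DMF, 110 °C), whose fluoride is para to CHO and flanked by hydrogens, should give the pentamer aldehyde F4 with ring F carrying CHO at C4. Baeyer–Villiger oxidation via the pentamer formate F5 gives the pentamer phenol F6, and SNAr of this with fluoro aldehyde 5 under the conditions of step 3 comes back at hexamer aldehyde 16. The same detour would serve for step 7.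

Step 18. Cleavage of eighteen ethers may stop short, the tert-butyl fragment may be captured by an electron-rich ring, and the free polyphenol may oxidise in air during isolation. The fallback separates ester removal from ether cleavage and isolates the product as a stable derivative. From 31, CF3CO2H with Et3SiH as cation trap in CH2Cl2, then toluene at 80 °C, should give via the methylated acid F7 the decarboxylated triol F8. BBr3 as in step 18, then Ac2O/pyridine on the crude polyphenol, gives the henicosaacetate F9, which can be chromatographed on silica. HCl in MeOH under argon then removes the acetates and comes back at 33.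

**Further compounds**

F1 | step 17 | octamer aldehyde, 3,5-dimethoxy-4-(ArO)benzaldehyde | O=Cc1cc(OC)c(Oc2cc(OC)c(OC)c(Oc3cc(OC)c(OC)c(OC)c3Oc3cc(OC)c(Oc4cc(OC)c(OC)c(OC)c4Oc4cc(OC)c(Oc5cc(OC)c(OC)c(OC)c5Oc5cc(OC)c(OC)c(OC)c5)c(OC)c4)c(OC)c3)c2)c(OC)c1
F2 | step 17 | octamer formate, 3,5-dimethoxy-4-(ArO)phenyl formate | O=COc1cc(OC)c(Oc2cc(OC)c(OC)c(Oc3cc(OC)c(OC)c(OC)c3Oc3cc(OC)c(Oc4cc(OC)c(OC)c(OC)c4Oc4cc(OC)c(Oc5cc(OC)c(OC)c(OC)c5Oc5cc(OC)c(OC)c(OC)c5)c(OC)c4)c(OC)c3)c2)c(OC)c1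
F3 | step 17 | octamer phenol, 3,5-dimethoxy-4-(ArO)phenol | Oc1cc(OC)c(Oc2cc(OC)c(OC)c(Oc3cc(OC)c(OC)c(OC)c3Oc3cc(OC)c(Oc4cc(OC)c(OC)c(OC)c4Oc4cc(OC)c(Oc5cc(OC)c(OC)c(OC)c5Oc5cc(OC)c(OC)c(OC)c5)c(OC)c4)c(OC)c3)c2)c(OC)c1
F4 | step 9 | B–F pentamer aldehyde (ring F C4–CHO, ring B C1 acetal) | CC1(C)COC(OC1)c1cc(OC)c(OC)c(Oc2cc(OC)c(OC)c(OC)c2Oc2cc(OC)c(Oc3cc(OC)c(OC)c(OC)c3Oc3cc(OC)c(C=O)c(OC)c3)c(OC)c2)c1
F5 | step 9 | B–F pentamer formate (ring F C4–OCHO) | CC1(C)COC(OC1)c1cc(OC)c(OC)c(Oc2cc(OC)c(OC)c(OC)c2Oc2cc(OC)c(Oc3cc(OC)c(OC)c(OC)c3Oc3cc(OC)c(OC=O)c(OC)c3)c(OC)c2)c1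
F6 | step 9 | B–F pentamer phenol (ring F C4–OH) | CC1(C)COC(OC1)c1cc(OC)c(OC)c(Oc2cc(OC)c(OC)c(OC)c2Oc2cc(OC)c(Oc3cc(OC)c(OC)c(OC)c3Oc3cc(OC)c(O)c(OC)c3)c(OC)c2)c1
F7 | step 18 | 3-(ArO)-2,4,6-trihydroxybenzoic acid (eighteen OMe) | OC(=O)c1c(O)cc(O)c(Oc2cc(OC)c(OC)c(Oc3cc(OC)c(OC)c(OC)c3Oc3cc(OC)c(Oc4cc(OC)c(OC)c(OC)c4Oc4cc(OC)c(Oc5cc(OC)c(OC)c(OC)c5Oc5cc(OC)c(OC)c(OC)c5)c(OC)c4)c(OC)c3)c2)c1O
F8 | step 18 | 2-(ArO)benzene-1,3,5-triol (eighteen OMe) | Oc1cc(O)c(Oc2cc(OC)c(OC)c(Oc3cc(OC)c(OC)c(OC)c3Oc3cc(OC)c(Oc4cc(OC)c(OC)c(OC)c4Oc4cc(OC)c(Oc5cc(OC)c(OC)c(OC)c5Oc5cc(OC)c(OC)c(OC)c5)c(OC)c4)c(OC)c3)c2)c(O)c1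
F9 | step 18 | henicosaacetate of the target | CC(=O)Oc1cc(OC(C)=O)c(Oc2cc(OC(C)=O)c(OC(C)=O)c(Oc3cc(OC(C)=O)c(OC(C)=O)c(OC(C)=O)c3Oc3cc(OC(C)=O)c(Oc4cc(OC(C)=O)c(OC(C)=O)c(OC(C)=O)c4Oc4cc(OC(C)=O)c(Oc5cc(OC(C)=O)c(OC(C)=O)c(OC(C)=O)c5Oc5cc(OC(C)=O)c(OC(C)=O)c(OC(C)=O)c5)c(OC(C)=O)c4)c(OC(C)=O)c3)c2)c(OC(C)=O)c1
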